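**Strategy.** The route rests on a Diels–Alder disconnection of the ester-bearing cyclohexene of the target (C3, C4=C5, C6, C7, C13 in the numbering of its name). Its C4=C5 bond is flanked by C6 (CO2Me) and by C3, which the C2 methylene links to cyclobutane carbon C1. Cleaving C3–C13 and C6–C7 gives a bicyclo[4.2.0]octa-2,4-diene whose cyclobutane carries the decenyl chain exo and, trans to it, an endo CH2-linked (2E,4E)-dienoate. One intramolecular [4+2] cycloaddition closes the cyclopentane with its leading bond and, last, the ester-bearing cyclohexene, setting four stereocentres. The two controlling cyclobutane centres come from alkaloid-mediated desymmetrisation of a meso cyclobutane anhydride and one epimerisation.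

Key step: step 13

Assumption: quinidine is taken to deliver methanol to the C8 carbonyl of the meso anhydride of step 1 (giving the 7R,8S hemiester, by analogy with other cis-fused cyclic meso anhydrides); if the sense is the opposite, quinine replaces it and nothing else changes.

Remark: the bicyclo[4.2.0]octa-2,4-dienes of steps 5 to 12 are drawn as the valence isomer the route makes directly; the isomer reached by disrotatory opening and reclosure (both ring-fusion centres inverted, C7 and C8 untouched) would converge on the same target after re-equilibration at about 65 °C.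

Step 1
Reactants: 1 maleic anhydride; 2 cyclohexa-1,4-diene
Product: 3 meso cis-anti-cis-bicyclo[4.2.0]oct-3-ene-7,8-dicarboxylic anhydride
Conditions: hν (Hg lamp, Pyrex), acetophenone (sensitiser), EtOAc, 10 °C, 2 in excess
Reagents that add atoms: none
Why: Sensitised [2+2] photocycloaddition of maleic anhydride to one isolated ring alkene (the skipped diene offers no thermal [4+2]); both new bonds form on one face of the cis ring alkene and of the cis anhydride, so the ring fusion is cis, the anti adduct is expected on steric grounds, and the product is meso.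

Step 2
Reactants: 3 meso anhydride
Product: 4 (1R,6S,7R,8S)-8-(methoxycarbonyl)bicyclo[4.2.0]oct-3-ene-7-carboxylic acid
Conditions: quinidine (1.1 equiv), MeOH (3 equiv), PhMe, −55 °C; then 2 M HCl
Reagents that add atoms: methanol, CO
Why: Cinchona-alkaloid-mediated desymmetrising methanolysis of a cyclic meso anhydride (general-base delivery of methanol to one enantiotopic carbonyl); this step fixes the absolute configuration of C7 and C8 and thereby of the whole route.

Step 3
Reactants: 4 cis hemiester
Product: 5 (1R,6S,7R,8S)-3,4-dibromo-8-(methoxycarbonyl)bicyclo[4.2.0]octane-7-carboxylic acid (trans-3,4-dibromide; either trans diastereomer is usable, one drawn)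
Conditions: Br2 (1.05 equiv), CH2Cl2, −78 °C
Reagents that add atoms: bromine, BrBr
Why: Electrophilic anti addition of bromine to the isolated cyclohexene; both carboxyl groups are exo and cannot reach the bromonium ion, so no bromolactonisation is expected.

Step 4
Reactants: 5 dibromide
Product: 6 (1R,6S,7R,8S)-8-(methoxycarbonyl)bicyclo[4.2.0]octa-2,4-diene-7-carboxylic acid (cis, both groups exo)
Conditions: DBU (4 equiv), THF, 50 °C
Reagents that add atoms: none
Why: Twofold E2 dehydrobromination (the classical cyclohexene to cyclohexa-1,3-diene sequence); the anti-periplanar hydrogens lie on the flanking CH2 groups, so the conjugated 2,4-diene should result and no stereocentre is touched.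

Step 5
Reactants: 6 cis diene hemiester
Product: 7 (1R,6S,7R,8R)-8-(methoxycarbonyl)bicyclo[4.2.0]octa-2,4-diene-7-carboxylic acid (trans; CO2H exo, CO2Me endo)
Conditions: NaOMe (3 equiv), MeOH, 40 °C; then 1 M HCl to pH 3
Reagents that add atoms: none
Why: Thermodynamic α-epimerisation of the ester (only C8 enolises, since methoxide does not deprotonate the carboxylate α-carbon) relieves the eclipsed cis carboxylate/ester pair and should give the trans isomer; C7 keeps the configuration from step 2.

Step 6
Reactants: 7 trans diene hemiester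
Product: 9 methyl (1S,6R,7R,8R)-8-(hydroxymethyl)bicyclo[4.2.0]octa-2,4-diene-7-carboxylate, via isobutyl carbonic mixed anhydride 8 (not isolated)
Conditions: i-BuOCOCl, N-methylmorpholine, THF, −15 °C; then NaBH4, H2O, 0 °C
Reagents that add atoms: isobutyl chloroformate, CC(C)COC(=O)Cl (present in intermediate 8 only)
Why: Chemoselective reduction of the acid through its mixed carbonic anhydride, which NaBH4 reduces while the methyl ester and the diene are inert; no stereocentre is involved.

Step 7
Reactants: 9 hydroxy ester
Product: 10 methyl (1S,6R,7R,8R)-8-(iodomethyl)bicyclo[4.2.0]octa-2,4-diene-7-carboxylate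
Conditions: I2, PPh3, imidazole, CH2Cl2, 0 °C
Reagents that add atoms: iodine, II
Why: Appel-type iodination of the primary alcohol by SN2 displacement of the oxyphosphonium group.

Step 8
Reactants: 11 9-bromonon-1-ene
Product: 12 (2E)-9-bromonon-2-ene
Conditions: [Cp*Ru(NCMe)(κ2-P,N-L)]PF6 (1 mol %; L = 4-tert-butyl-2-(di-isopropylphosphino)-1-methylimidazole), acetone, 23 °C
Reagents that add atoms: none
Why: Catalyst-controlled one-position alkene transposition by a bifunctional ruthenium P,N complex (metal-assisted allylic hydrogen shuttle), a reaction type that stops at the (E)-2-alkene; the E geometry of the side chain is set here.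

Step 9
Reactants: 10 iodide; 12 (2E)-9-bromonon-2-ene
Product: 14 methyl (1R,6R,7S,8R)-8-[(8E)-dec-8-en-1-yl]bicyclo[4.2.0]octa-2,4-diene-7-carboxylate, via (7E)-non-7-en-1-ylmagnesium bromide 13 (not isolated)
Conditions: 12, Mg, THF, 40 °C; then 10, Li2CuCl4 (3 mol %), NMP (4 equiv), THF, −20 → 0 °C
Reagents that add atoms: magnesium, [Mg] (present in intermediate 13 only)
Why: Copper-catalysed sp3–sp3 cross-coupling of a primary alkyl iodide with a Grignard reagent, which at low temperature should outrun addition to the hindered secondary methyl ester; no stereocentre is involved.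

Step 10
Reactants: 14 ester
Product: 15 (1R,6R,7S,8R)-8-[(8E)-dec-8-en-1-yl]bicyclo[4.2.0]octa-2,4-diene-7-carbaldehyde
Conditions: i-Bu2AlH (1.1 equiv), CH2Cl2, −78 °C; then MeOH, aq. KNaC4H4O6
Reagents that add atoms: none
Why: Partial reduction of the methyl ester at −78 °C, where the aluminium hemiacetal persists until work-up; the α-centre C7 is already in its more stable trans arrangement.

Step 11
Reactants: 15 aldehyde; 16 (methoxymethyl)triphenylphosphonium chloride
Product: 18 2-[(1R,6S,7S,8S)-8-[(8E)-dec-8-en-1-yl]bicyclo[4.2.0]octa-2,4-dien-7-yl]acetaldehyde, via methyl enol ether 17 (not isolated)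
Conditions: 16, NaN(SiMe3)2, THF, 0 °C; 15, −78 → 0 °C; then 1 M HCl, THF, 23 °C
Reagents that add atoms: water, O
Why: Wittig methoxymethylenation followed by acid hydrolysis of the enol ether, the standard one-carbon homologation of an aldehyde; the ylide is added cold to keep the α-centre intact.

Step 12
Reactants: 18 aldehyde; 19 trimethyl 4-phosphonocrotonate
Product: 20 methyl (2E,4E)-6-[(1R,6S,7S,8S)-8-[(8E)-dec-8-en-1-yl]bicyclo[4.2.0]octa-2,4-dien-7-yl]hexa-2,4-dienoate
Conditions: 19, LiN(SiMe3)2, THF, −78 °C; then 18, −78 → 0 °C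
Reagents that add atoms: none
Why: Vinylogous Horner–Wadsworth–Emmons olefination; the stabilised phosphonate anion should give the new C4=C5 bond E and keep the C2=C3 bond E.

Step 13
Reactants: 20 trienyl dienoate
Product: 21 methyl (1S,3S,6R,7R,10R,11S,12S,13S)-11-[(8E)-dec-8-en-1-yl]tetracyclo[5.4.2.0^3,13.0^10,12]trideca-4,8-diene-6-carboxylate (CNP0133550.1)
Conditions: CH2Cl2 (0.02 M), BHT (cat.), 12 kbar, 40 °C
Reagents that add atoms: none
Why: The step is a concerted but asynchronous intramolecular [4+2] cycloaddition of inverse electron demand in which the (2E,4E)-dienoate is the 4π partner and the C4=C5 bond of the ring diene the 2π partner; the bond from the diene δ-carbon (C5′) to ring C5 leads and closes the cyclopentane, the bond from the ester α-carbon (C2′) to ring C4 lags and completes the ester-bearing cyclohexene, which is therefore the last ring of the skeleton to close. The closest known reaction type is the thermal type 1 intramolecular Diels–Alder reaction of endo-7-(penta-2,4-dienyl)bicyclo[4.2.0]octa-2,4-dienes (endiandric-acid-type cascade), here run under pressure instead of heat. Modes of closure: the cyclopentane forms as the three-atom-tether ring of the cycloaddition (tether C6–C7–C6′ of 20), the cyclohexene as the [4+2] ring itself. Stereocontrol: suprafacial addition to the cis ring alkene makes the hydrogens at C7 and C13 of 21 cis, the endo CH2 tether can deliver the diene only to the face of the cyclohexadiene syn to the cyclobutane and only in the exo orientation (trans ring fusion at C3–C13), and the E,E geometry of the diene places CO2Me at C6 cis to the C2 methylene, so all four new centres follow from C7 and C8 of 20. The selectivities needed are periselectivity (side-chain diene as 4π partner, not the ring diene with the γ,δ-alkene as 2π partner), which the match of the acceptor-polarised diene with the electron-rich ring alkene and the precedent of the reaction type should secure, and retention of configuration at the cyclobutane centres, which 12 kbar at 40 °C should secure because pressure accelerates the cycloaddition while the cyclooctatriene valence isomer should not open conrotatorily to the achiral tetraene at that temperature.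

**Compound list**

1 | maleic anhydride | O=C1OC(=O)C=C1 | starting material
2 | cyclohexa-1,4-diene | C1=CCC=CC1 | starting material
3 | meso (1R,6S,7R,8S)-bicyclo[4.2.0]oct-3-ene-7,8-dicarboxylic anhydride (cis ring fusion, anhydride anti to the six-membered ring) | O=C1OC(=O)[C@@H]2[C@H]3CC=CC[C@H]3[C@H]12 | intermediate
4 | (1R,6S,7R,8S)-8-(methoxycarbonyl)bicyclo[4.2.0]oct-3-ene-7-carboxylic acid | OC(=O)[C@@H]1[C@H]2CC=CC[C@H]2[C@@H]1C(=O)OC | intermediate
5 | (1R,6S,7R,8S)-3,4-dibromo-8-(methoxycarbonyl)bicyclo[4.2.0]octane-7-carboxylic acid, trans-3,4-dibromide (one trans diastereomer drawn) | OC(=O)[C@@H]1[C@H]2C[C@@H](Br)[C@H](Br)C[C@H]2[C@@H]1C(=O)OC | intermediate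
6 | (1R,6S,7R,8S)-8-(methoxycarbonyl)bicyclo[4.2.0]octa-2,4-diene-7-carboxylic acid | OC(=O)[C@@H]1[C@H]2C=CC=C[C@H]2[C@@H]1C(=O)OC | intermediate
7 | (1R,6S,7R,8R)-8-(methoxycarbonyl)bicyclo[4.2.0]octa-2,4-diene-7-carboxylic acid | OC(=O)[C@@H]1[C@H]2C=CC=C[C@H]2[C@H]1C(=O)OC | intermediate
8 | isobutyl carbonic mixed anhydride of 7 | CC(C)COC(=O)OC(=O)[C@@H]1[C@H]2C=CC=C[C@H]2[C@H]1C(=O)OC | intermediate (not isolated)
9 | methyl (1S,6R,7R,8R)-8-(hydroxymethyl)bicyclo[4.2.0]octa-2,4-diene-7-carboxylate | OC[C@@H]1[C@H]2C=CC=C[C@H]2[C@H]1C(=O)OC | intermediate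
10 | methyl (1S,6R,7R,8R)-8-(iodomethyl)bicyclo[4.2.0]octa-2,4-diene-7-carboxylate | IC[C@@H]1[C@H]2C=CC=C[C@H]2[C@H]1C(=O)OC | intermediate
11 | 9-bromonon-1-ene | C=CCCCCCCCBr | starting material
12 | (2E)-9-bromonon-2-ene | C/C=C/CCCCCCBr | intermediate
13 | (7E)-non-7-en-1-ylmagnesium bromide | C/C=C/CCCCCC[Mg]Br | intermediate (not isolated)
14 | methyl (1R,6R,7S,8R)-8-[(8E)-dec-8-en-1-yl]bicyclo[4.2.0]octa-2,4-diene-7-carboxylate | C/C=C/CCCCCCC[C@@H]1[C@H]2C=CC=C[C@H]2[C@H]1C(=O)OC | intermediate
15 | (1R,6R,7S,8R)-8-[(8E)-dec-8-en-1-yl]bicyclo[4.2.0]octa-2,4-diene-7-carbaldehyde | C/C=C/CCCCCCC[C@@H]1[C@H]2C=CC=C[C@H]2[C@H]1C=O | intermediate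
16 | (methoxymethyl)triphenylphosphonium chloride | COC[P+](c1ccccc1)(c1ccccc1)c1ccccc1.[Cl-] | starting material
17 | 8-[(8E)-dec-8-en-1-yl]-7-(2-methoxyethenyl)bicyclo[4.2.0]octa-2,4-diene (enol ether E/Z mixture, core as in 15) | C/C=C/CCCCCCC[C@@H]1[C@H]2C=CC=C[C@H]2[C@H]1C=COC | intermediate (not isolated)
18 | 2-[(1R,6S,7S,8S)-8-[(8E)-dec-8-en-1-yl]bicyclo[4.2.0]octa-2,4-dien-7-yl]acetaldehyde | C/C=C/CCCCCCC[C@@H]1[C@H]2C=CC=C[C@H]2[C@H]1CC=O | intermediate
19 | trimethyl 4-phosphonocrotonate, methyl (2E)-4-(dimethoxyphosphoryl)but-2-enoate | COC(=O)/C=C/CP(=O)(OC)OC | starting material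
20 | methyl (2E,4E)-6-[(1R,6S,7S,8S)-8-[(8E)-dec-8-en-1-yl]bicyclo[4.2.0]octa-2,4-dien-7-yl]hexa-2,4-dienoate | C/C=C/CCCCCCC[C@@H]1[C@H]2C=CC=C[C@H]2[C@H]1C/C=C/C=C/C(=O)OC | intermediate
21 | methyl (1S,3S,6R,7R,10R,11S,12S,13S)-11-[(8E)-dec-8-en-1-yl]tetracyclo[5.4.2.0^3,13.0^10,12]trideca-4,8-diene-6-carboxylate | C/C=C/CCCCCCC[C@@H]1[C@H]2C=C[C@@H]3[C@@H]4[C@H]2[C@H]1C[C@H]4C=C[C@H]3C(=O)OC | target

Total step count: 13. Longest linear sequence: 12 (steps 1–7 and 9–13; step 8 is the one-step side branch).

**Steps most likely to fail**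

Step 13. The acceptor-substituted diene may react too slowly, or with the wrong periselectivity (ring diene as 4π partner, γ,δ-alkene of the dienoate as 2π partner, giving a bicyclo[2.2.2]octene). Any heating used to force conversion would let the cyclooctatriene valence isomer open conrotatorily to the achiral tetraene, so that enantiomeric purity is lost. The fallback runs the cycloaddition at the alcohol oxidation level, where the side chain is a neutral diene as in the parent reaction type. It sets out from 20: i-Bu2AlH (CH2Cl2, −78 °C) should give the dienol F1; the same pressure-promoted cycloaddition should give the tetracyclic alcohol F2; oxidation (TEMPO cat., PhI(OAc)2, MeCN–H2O) should give the carboxylic acid F3; Me3SiCHN2 in MeOH–PhMe returns to the route at 21.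

Step 9. The Grignard reagent may add to the neighbouring methyl ester, iodine–magnesium exchange may compete, or substitution at the β-branched primary carbon may be too slow. The fallback replaces the organomagnesium coupling by sulfone alkylation and reductive desulfonylation. It sets out from 12 and 10: 12 with PhSO2Na (DMF, 60 °C) should give the sulfone F4; its α-lithio derivative (n-BuLi, THF, −78 °C) is alkylated with 10 (DMPU, −78 → −20 °C) to the alkylated sulfone F5; sodium amalgam (6% Na in Hg, Na2HPO4, MeOH, −20 °C) should remove the sulfonyl group and return to the route at 14.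

Step 1. Excited maleic anhydride or the sensitiser may abstract hydrogen from the doubly allylic CH2 groups (reduction, ene-type adducts, aromatisation) instead of adding, and the cycloadduct may form as a syn/anti mixture. The fallback builds the same skeleton thermally. It sets out from 1: sensitised photocycloaddition with acetylene should give cis-cyclobut-3-ene-1,2-dicarboxylic anhydride F6; a Diels–Alder reaction of its strained alkene with buta-1,3-diene (PhMe, sealed tube, 110 °C), anti to the anhydride ring, returns to the route at 3.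

**Further compounds**

F1 | step 13 | (2E,4E)-6-[(1R,6S,7S,8S)-8-[(8E)-dec-8-en-1-yl]bicyclo[4.2.0]octa-2,4-dien-7-yl]hexa-2,4-dien-1-ol | C/C=C/CCCCCCC[C@@H]1[C@H]2C=CC=C[C@H]2[C@H]1C/C=C/C=C/CO
F2 | step 13 | [(1S,3S,6R,7R,10R,11S,12S,13S)-11-[(8E)-dec-8-en-1-yl]tetracyclo[5.4.2.0^3,13.0^10,12]trideca-4,8-dien-6-yl]methanol | C/C=C/CCCCCCC[C@@H]1[C@H]2C=C[C@@H]3[C@@H]4[C@H]2[C@H]1C[C@H]4C=C[C@H]3CO
F3 | step 13 | (1S,3S,6R,7R,10R,11S,12S,13S)-11-[(8E)-dec-8-en-1-yl]tetracyclo[5.4.2.0^3,13.0^10,12]trideca-4,8-diene-6-carboxylic acid | C/C=C/CCCCCCC[C@@H]1[C@H]2C=C[C@@H]3[C@@H]4[C@H]2[C@H]1C[C@H]4C=C[C@H]3C(=O)O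
F4 | step 9 | [(7E)-non-7-ene-1-sulfonyl]benzene | C/C=C/CCCCCCS(=O)(=O)c1ccccc1
F5 | step 9 | methyl 8-[(8E)-2-(benzenesulfonyl)dec-8-en-1-yl]bicyclo[4.2.0]octa-2,4-diene-7-carboxylate (core as in 14, either configuration at the sulfone carbon) | C/C=C/CCCCCC(S(=O)(=O)c1ccccc1)C[C@@H]1[C@H]2C=CC=C[C@H]2[C@H]1C(=O)OC
F6 | step 1 | cis-cyclobut-3-ene-1,2-dicarboxylic anhydride | O=C1OC(=O)[C@@H]2C=C[C@H]12
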